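**Strategy.** The tetrahydrofuran (O1, C2 aryl, C3 hydroxymethyl, C4 aroyl, C5) is cut at O1–C5. Because C5 is an unsubstituted methylene and C3/C4 can be carried as a C3=C4 double bond, the ring simplifies to a 2,5-dihydrofuran with C2 as its only stereocentre. Iodo-etherification of an α-allenic alcohol forms O1–C5, closes the ring and leaves iodine on C4 as the handle for the aroyl group, all in one operation. The precursor is (S)-1-(3,4-dimethoxyphenyl)-2-(silyloxymethyl)buta-2,3-dien-1-ol, with the C2 hydroxyl free and the C6 oxygen silylated. C3 and C4 are set afterwards by conjugate reduction under control of C2.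

Key step: step 4

Remark: ring atoms are numbered O1, C2 (aryl), C3, C4, C5 throughout, C6 is the CH2O carbon on C3 and C7 the carbon on C4. The antipode of the chromium ligand that gives Re-face addition (S carbinol) is assumed to be available and is the one used.

**Step 1**
Reactants: 1 but-2-yne-1,4-diol
Product: 2 4-[(tert-butyldimethylsilyl)oxy]but-2-yn-1-ol
Conditions: NaH (1.0 equiv), THF, 0 °C → rt; then TBSCl (1.0 equiv), rt
Reagents that add atoms: tert-butyldimethylsilyl chloride, CC(C)(C)[Si](C)(C)Cl
Why: O-silylation of a sodium alkoxide, in which one equivalent of NaH turns the symmetrical diol into its sparingly soluble mono-alkoxide, so that a single silylation should dominate over bis-silylation.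

**Step 2**
Reactants: 2 4-[(tert-butyldimethylsilyl)oxy]but-2-yn-1-ol
Product: 3 [(4-bromobut-2-yn-1-yl)oxy](tert-butyl)dimethylsilane
Conditions: CBr4 (1.2 equiv), PPh3 (1.25 equiv), CH2Cl2, 0 °C
Reagents that add atoms: carbon tetrabromide, BrC(Br)(Br)Br
Why: Appel reaction, in which the primary propargylic hydroxyl is activated as an alkoxyphosphonium ion and displaced by bromide (SN2) under neutral conditions that the TBS ether tolerates.

**Step 3**
Reactants: 3 [(4-bromobut-2-yn-1-yl)oxy](tert-butyl)dimethylsilane; 4 3,4-dimethoxybenzaldehyde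
Product: 6 (S)-2-{[(tert-butyldimethylsilyl)oxy]methyl}-1-(3,4-dimethoxyphenyl)buta-2,3-dien-1-ol, via trimethylsilyl ether 5 (not isolated)
Conditions: CrCl2 (10 mol %), chiral tridentate 1,8-bis(oxazolinyl)carbazole ligand (10 mol %), Mn (2 equiv), i-Pr2NEt (30 mol %), TMSCl (1.2 equiv), THF, rt; then K2CO3, MeOH, 0 °C
Reagents that add atoms: chlorotrimethylsilane, C[Si](C)(C)Cl (its Me3Si group is present in 5 only and is removed before 6 is isolated)
Why: Catalytic asymmetric Nozaki–Hiyama allenylation, in which the propargylchromium(III) species from 3 adds through its γ-carbon (SE2′) to the aldehyde inside the chiral ligand sphere, which should direct attack to the Re face and set C2 as S, while TMSCl releases the chromium alkoxide as silyl ether 5 for turnover and carbonate methanolysis frees the carbinol without touching the TBS ether.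

**Step 4**
Reactants: 6 (S)-2-{[(tert-butyldimethylsilyl)oxy]methyl}-1-(3,4-dimethoxyphenyl)buta-2,3-dien-1-ol
Product: 7 (S)-tert-butyl{[2-(3,4-dimethoxyphenyl)-4-iodo-2,5-dihydrofuran-3-yl]methoxy}dimethylsilane
Conditions: NIS (1.2 equiv), NaHCO3, CH2Cl2, 0 °C → rt, dark
Reagents that add atoms: N-iodosuccinimide, O=C1CCC(=O)N1I
Why: NIS transfers I+ reversibly to the allene, and only the iodonium ion on the outer C4=C5 bond is positioned for ring formation, so the C2 hydroxyl should open it from the rear at the terminal carbon C5 and the succinimide anion should take up the proton, leaving iodine on C4. The closest known reaction type is the halo-etherification of α-allenic alcohols to 3-halo-2,5-dihydrofurans. The ring closes in the 5-endo-trig mode, which is not penalised here because the C4=C5 π-bond is perpendicular to the C3=C4 π-bond and therefore lies in the plane that holds C2 and its oxygen. No stereocentre is created and no bond to C2 is made or broken, so the S configuration of C2 is carried through unchanged. The step needs oxygen selectivity (the C2 hydroxyl and not the C6 oxygen, which is also α to the allene), site selectivity (allene and not the dimethoxyarene) and freedom from ionisation at the benzylic carbinol. These are secured by the silyl ether on C6, by the absence of acid (bicarbonate buffer) and by the low temperature in a non-polar solvent.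

**Step 5**
Reactants: 7 (S)-tert-butyl{[2-(3,4-dimethoxyphenyl)-4-iodo-2,5-dihydrofuran-3-yl]methoxy}dimethylsilane; 8 3,4,5-trimethoxybenzaldehyde
Product: 9 (2S)-3-{[(tert-butyldimethylsilyl)oxy]methyl}-2-(3,4-dimethoxyphenyl)-4-[hydroxy(3,4,5-trimethoxyphenyl)methyl]-2,5-dihydrofuran (C7 epimers)
Conditions: CrCl2 (4 equiv), NiCl2 (2 mol %), DMF, rt
Reagents that add atoms: none
Why: Nozaki–Hiyama–Kishi coupling, in which nickel inserts into the C4–I bond and hands the vinyl group to chromium(III), whose mild nucleophile should add only to the aldehyde and tolerate the silyl ether and the ring oxygen; the new carbinol centre C7 is formed without control and is erased in step 6.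

**Step 6**
Reactants: 9 (2S)-3-{[(tert-butyldimethylsilyl)oxy]methyl}-2-(3,4-dimethoxyphenyl)-4-[hydroxy(3,4,5-trimethoxyphenyl)methyl]-2,5-dihydrofuran
Product: 10 (2S)-3-{[(tert-butyldimethylsilyl)oxy]methyl}-2-(3,4-dimethoxyphenyl)-4-(3,4,5-trimethoxybenzoyl)-2,5-dihydrofuran
Conditions: DMP (1.3 equiv), NaHCO3, CH2Cl2, 0 °C → rt
Reagents that add atoms: none
Why: Dess–Martin oxidation of a secondary alcohol that is both allylic and benzylic, chosen because the buffered, non-basic reagent should neither dehydrogenate the dihydrofuran to a furan nor deprotonate the γ-position C2 of the enone formed.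

**Step 7**
Reactants: 10 (2S)-3-{[(tert-butyldimethylsilyl)oxy]methyl}-2-(3,4-dimethoxyphenyl)-4-(3,4,5-trimethoxybenzoyl)-2,5-dihydrofuran
Product: 12 (2R,3R,4S)-3-{[(tert-butyldimethylsilyl)oxy]methyl}-2-(3,4-dimethoxyphenyl)-4-(3,4,5-trimethoxybenzoyl)tetrahydrofuran, via dimethylphenylsilyl enol ether 11 (not isolated)
Conditions: Cu(OAc)2·H2O (5 mol %), 1,2-(Ph2P)2C6H4 (5 mol %), PhMe2SiH (2 equiv), toluene, rt → 40 °C; then K2CO3, MeOH, rt
Reagents that add atoms: dimethylphenylsilane, C[SiH](C)c1ccccc1 (its silyl group is present in 11 only and is removed before 12 is isolated)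
Why: Ligand-accelerated copper hydride conjugate reduction (Stryker type) with silyl trapping, in which L·Cu–H should add to C3 from the face opposite the C2 aryl so that the C3 side chain ends up cis to the aryl (3R), the enolate is held as silyl enol ether 11 so the aryl ketone is not reduced further, and carbonate methanolysis with equilibration of the enolisable C4 should place the aroyl group trans to the C3 substituent (4S).

**Step 8**
Reactants: 12 (2R,3R,4S)-3-{[(tert-butyldimethylsilyl)oxy]methyl}-2-(3,4-dimethoxyphenyl)-4-(3,4,5-trimethoxybenzoyl)tetrahydrofuran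
Product: 13 [(3S,4R,5R)-5-(3,4-dimethoxyphenyl)-4-(hydroxymethyl)oxolan-3-yl](3,4,5-trimethoxyphenyl)methanone, the target, i.e. (2R,3R,4S) in the ring numbering used here
Conditions: HF·pyridine, pyridine, THF, 0 °C → rt
Reagents that add atoms: none
Why: Fluoride-mediated desilylation of a primary TBS ether under buffered, nearly neutral conditions that should neither epimerise C4 nor ionise the benzylic C2–O1 bond.

**Compound list**
1 | but-2-yne-1,4-diol | OCC#CCO | starting material
2 | 4-[(tert-butyldimethylsilyl)oxy]but-2-yn-1-ol | CC(C)(C)[Si](C)(C)OCC#CCO | intermediate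
3 | [(4-bromobut-2-yn-1-yl)oxy](tert-butyl)dimethylsilane | CC(C)(C)[Si](C)(C)OCC#CCBr | intermediate
4 | 3,4-dimethoxybenzaldehyde | COc1ccc(C=O)cc1OC | starting material
5 | (S)-2-{[(tert-butyldimethylsilyl)oxy]methyl}-1-(3,4-dimethoxyphenyl)-1-[(trimethylsilyl)oxy]buta-2,3-diene, formed in the flask | COc1ccc([C@H](O[Si](C)(C)C)C(CO[Si](C)(C)C(C)(C)C)=C=C)cc1OC | intermediate
6 | (S)-2-{[(tert-butyldimethylsilyl)oxy]methyl}-1-(3,4-dimethoxyphenyl)buta-2,3-dien-1-ol | COc1ccc([C@H](O)C(CO[Si](C)(C)C(C)(C)C)=C=C)cc1OC | intermediate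
7 | (S)-tert-butyl{[2-(3,4-dimethoxyphenyl)-4-iodo-2,5-dihydrofuran-3-yl]methoxy}dimethylsilane | COc1ccc([C@@H]2OCC(I)=C2CO[Si](C)(C)C(C)(C)C)cc1OC | intermediate
8 | 3,4,5-trimethoxybenzaldehyde | COc1cc(C=O)cc(OC)c1OC | starting material
9 | (2S)-3-{[(tert-butyldimethylsilyl)oxy]methyl}-2-(3,4-dimethoxyphenyl)-4-[hydroxy(3,4,5-trimethoxyphenyl)methyl]-2,5-dihydrofuran, both C7 epimers | COc1ccc([C@@H]2OCC(C(O)c3cc(OC)c(OC)c(OC)c3)=C2CO[Si](C)(C)C(C)(C)C)cc1OC | intermediate
10 | (2S)-3-{[(tert-butyldimethylsilyl)oxy]methyl}-2-(3,4-dimethoxyphenyl)-4-(3,4,5-trimethoxybenzoyl)-2,5-dihydrofuran | COc1ccc([C@@H]2OCC(C(=O)c3cc(OC)c(OC)c(OC)c3)=C2CO[Si](C)(C)C(C)(C)C)cc1OC | intermediate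
11 | (2R,3R)-3-{[(tert-butyldimethylsilyl)oxy]methyl}-2-(3,4-dimethoxyphenyl)-4-{[dimethyl(phenyl)silyl]oxy(3,4,5-trimethoxyphenyl)methylidene}tetrahydrofuran, enol ether geometry not defined, formed in the flask | COc1ccc([C@@H]2OCC(=C(O[Si](C)(C)c3ccccc3)c3cc(OC)c(OC)c(OC)c3)[C@@H]2CO[Si](C)(C)C(C)(C)C)cc1OC | intermediate
12 | (2R,3R,4S)-3-{[(tert-butyldimethylsilyl)oxy]methyl}-2-(3,4-dimethoxyphenyl)-4-(3,4,5-trimethoxybenzoyl)tetrahydrofuran | COc1ccc([C@@H]2OC[C@@H](C(=O)c3cc(OC)c(OC)c(OC)c3)[C@@H]2CO[Si](C)(C)C(C)(C)C)cc1OC | intermediate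
13 | [(3S,4R,5R)-5-(3,4-dimethoxyphenyl)-4-(hydroxymethyl)oxolan-3-yl](3,4,5-trimethoxyphenyl)methanone | COc1ccc([C@@H]2OC[C@@H](C(=O)c3cc(OC)c(OC)c(OC)c3)[C@@H]2CO)cc1OC | target

**Total step count:** 8
**Longest linear sequence:** 8 steps (1 → 2 → 3 → 6 → 7 → 9 → 10 → 12 → 13)

**Steps most likely to fail**

Step 7. Hydrocupration of the tetrasubstituted, electron-rich C3=C4 bond may be too slow. Hydride may instead be delivered to the carbonyl carbon, or the enone may lose its C2 integrity by γ-deprotonation before it is reduced. The fallback moves saturation ahead of the oxidation and uses hydroxyl-directed homogeneous hydrogenation. It sets out from 9. With [Ir(cod)(PCy3)(py)]PF6 and H2 (1 atm) in CH2Cl2, the C7 hydroxyl should hold the catalyst while the C2 aryl blocks one face, so both hydrogens should arrive anti to the aryl. This should give (2R,3R,4R)-3-{[(tert-butyldimethylsilyl)oxy]methyl}-2-(3,4-dimethoxyphenyl)-4-[hydroxy(3,4,5-trimethoxyphenyl)methyl]tetrahydrofuran F1, the all-cis alcohol. Dess–Martin oxidation should then give (2R,3R,4R)-3-{[(tert-butyldimethylsilyl)oxy]methyl}-2-(3,4-dimethoxyphenyl)-4-(3,4,5-trimethoxybenzoyl)tetrahydrofuran F2, the all-cis ketone. DBU in CH2Cl2 should epimerise C4 to the trans ketone, at which point the route is rejoined at 12.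

Step 3. Enantiofacial discrimination may be insufficient with the oxygenated propargyl partner. Addition may also occur through the α-carbon to give the homopropargylic alcohol, or the organochromium species may lose silanolate by 1,4-elimination. The fallback gives up catalytic control and resolves instead. It sets out from 3 and 4. An indium-mediated Barbier allenylation (In, THF/aq. NH4Cl, rt) should give racemic 2-{[(tert-butyldimethylsilyl)oxy]methyl}-1-(3,4-dimethoxyphenyl)buta-2,3-dien-1-ol F3. Esterification with (R)-2-methoxy-2-phenylacetic acid (EDC, cat. DMAP, CH2Cl2, 0 °C) and chromatographic separation of the diastereomers should give (S)-2-{[(tert-butyldimethylsilyl)oxy]methyl}-1-(3,4-dimethoxyphenyl)buta-2,3-dien-1-yl (R)-2-methoxy-2-phenylacetate F4, whose configuration can be assigned from the mandelate itself. Methanolysis (K2CO3, MeOH) should then return the route to 6.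

Step 5. The vinylmetal intermediate carries the ring oxygen anti-periplanar on C5 and may fragment by β-alkoxide loss, reopening the ring. The hindered tetrasubstituted iodide may also be reduced to the C–H compound instead of adding to the aldehyde. The fallback forms the ketone directly under palladium catalysis, where such elimination is not expected. It sets out from 7. A carbonylative Suzuki–Miyaura coupling with (3,4,5-trimethoxyphenyl)boronic acid (CO 1 atm, PdCl2(dppf), K2CO3, anisole, 80 °C) should give the enone and rejoin the route at 10, so that step 6 is no longer needed. This fallback makes no compound outside the list (F0).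

**Further compounds**
F1 | step 7 | (2R,3R,4R)-3-{[(tert-butyldimethylsilyl)oxy]methyl}-2-(3,4-dimethoxyphenyl)-4-[hydroxy(3,4,5-trimethoxyphenyl)methyl]tetrahydrofuran, both C7 epimers | COc1ccc([C@@H]2OC[C@H](C(O)c3cc(OC)c(OC)c(OC)c3)[C@@H]2CO[Si](C)(C)C(C)(C)C)cc1OC
F2 | step 7 | (2R,3R,4R)-3-{[(tert-butyldimethylsilyl)oxy]methyl}-2-(3,4-dimethoxyphenyl)-4-(3,4,5-trimethoxybenzoyl)tetrahydrofuran | COc1ccc([C@@H]2OC[C@H](C(=O)c3cc(OC)c(OC)c(OC)c3)[C@@H]2CO[Si](C)(C)C(C)(C)C)cc1OC
F3 | step 3 | racemic 2-{[(tert-butyldimethylsilyl)oxy]methyl}-1-(3,4-dimethoxyphenyl)buta-2,3-dien-1-ol | COc1ccc(C(O)C(CO[Si](C)(C)C(C)(C)C)=C=C)cc1OC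
F4 | step 3 | (S)-2-{[(tert-butyldimethylsilyl)oxy]methyl}-1-(3,4-dimethoxyphenyl)buta-2,3-dien-1-yl (R)-2-methoxy-2-phenylacetate | COc1ccc([C@H](OC(=O)[C@H](OC)c2ccccc2)C(CO[Si](C)(C)C(C)(C)C)=C=C)cc1OC
F0 | step 5 | none | none
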